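Readings and results come from a simulation from invented constants.

Read fractions. What matters here is what share of the substrate has turned, and how fast the remainder goes.

| flask | substrate | partner | catalyst | time |
|---|---|---|---|---|
| Thursday's | 150 mM | 150 mM | 4.50 mM |  |
| Sunday's | 90.0 mM | 90.0 mM | 4.50 mM |  |
| Friday's | 150 mM | 75.0 mM | 4.50 mM |  |
| Saturday's | 150 mM | 450 mM | 2.20 mM | 130 min |

| run | time / min | [product] / mM |
|---|---|---|
| Thursday's run | 26 | 36.7 |
| Thursday's run | 52 | 65.0 |
| Thursday's run | 78 | 84.5 |
| Thursday's run | 100 | 97.0 |
| Thursday's run | 130 | 108.1 |
| Sunday's run | 26 | 22.7 |
| Sunday's run | 52 | 38.7 |
| Sunday's run | 78 | 51.0 |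
| Sunday's run | 100 | 58.8 |
| Sunday's run | 130 | 66.8 |
| Friday's run | 26 | 30.8 |
| Friday's run | 52 | 53.5 |
| Friday's run | 78 | 64.5 |
| Friday's run | 100 | 67.4 |
| Friday's run | 130 | 69.3 |

(readings scatter by 0.4 mM)

- Overall: substrate + partner -> product, with catalyst as catalyst.
- Constant volume, constant temperature.
- Readings of a species count what is bound in complexes too.
- "The second partner" is partner.
- An order is taken over about fifteen percent of the charge, up and down.

- apparent order in [partner] of the starting rate, round the charge of the Thursday's run (the rate where two percent of its substrate have turned into product)
- apparent order in [substrate] of the starting rate, round the charge of the Thursday's run (the rate where two percent of its substrate have turned into product) (one fixed amount of product, the same in the runs compared)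
- product in the Saturday's run at 130 min, as a share of the substrate charged
- which of these the readings show (the second partner ties up the catalyst / two substrates go astray together / nothing beyond the main steps / the substrate kills the catalyst / the second partner is lost in pairs)

Two chemists argue over Saturday's flask with one tool, a clock, here read from the first reading of Thursday's run as 0.0108 min⁻¹: the logarithm of one over the unturned fraction of substrate, divided by the time. It is a pseudo-first-order constant, and it belongs to Thursday's catalyst, so for Saturday both scale it by 0.489.

The colleague holds that the substrate kills the catalyst. Thursday's clock, read over the whole run, has sagged to 0.00981 min⁻¹, and Saturday has Thursday's substrate charge and the same 130 min to wear through. So the colleague takes that slower clock, which gives 46.4 %.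

The forecaster objects with Friday's run, charged with Thursday's substrate and catalyst but with partner as the limiting reagent. Over the last 30.0 min, Friday's run made 0.0127 of its substrate charge and Thursday's 0.0740, though Friday's product stood at 92.4 % of its partner charge at the end. The forecast reads this as “A loss that grows steeply with partner concentration fits pairwise partner loss”. It names the second partner is lost in pairs, gives orders of 0.15 in partner and 0.8 in substrate, and keeps the early clock for Saturday, where partner stands at 3.00 times the substrate. It takes 0.0115 per minute for Thursday's catalyst, scales that to Saturday's, and gets 50 %. My own reckoning differs: with my early clock of 0.0108 min⁻¹, it gives 49.6 %.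

The forecaster grants the colleague Thursday's and Sunday's runs, each charged with equal substrate and partner: Sunday's whole-run clock reads 0.0104 min⁻¹ beside Thursday's 0.00981 min⁻¹, so in these runs a whole-run clock serves as a description.

Saturday's flask gave product equal to 52.6 % of its substrate charge at 130 min; the orders round Thursday's charge are 0.14 in partner and 0.88 in substrate, and the verdict is that the second partner is lost in pairs.

    catalyst + substrate → catalyst-substrate complex (2.898 L mol⁻¹ min⁻¹)
    catalyst-substrate complex + partner → product + catalyst (19.38 L mol⁻¹ min⁻¹)
    2 partner → lost reagent (0.02922 L mol⁻¹ min⁻¹)

The apparent order in catalyst early in Thursday's run was 0.99. Saturday's own clock reads 0.00574 min⁻¹ against the scaled 0.00528 min⁻¹. Sunday's flask has Thursday's catalyst charge, and the half-life from Thursday's early clock is 64.2 min; Sunday's product came to half of its substrate charge at 63.9 min.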